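## The problem

The target is a linear trimer of flavan-3-ols. An upper (−)-epicatechin 3-O-gallate (T) is bonded from its C4 to C6 of a middle (−)-epicatechin 3-O-gallate (M), and C4 of M is bonded to C8 of a lower (+)-catechin (L) whose 3-hydroxyl is free; each unit has an aromatic ring A fused to the pyran ring C and a catechol ring B at C2. Both interflavan bonds are β, that is trans to the ester oxygen on the neighbouring C3, and the 4→6 bond between T and M is the difficult one, because in the usual Friedel–Crafts union of flavan units C8 of the phloroglucinol ring reacts ahead of C6. Of the eight stereocentres, C2 and C3 of T and of L come from the chiral pool and C4 of T can be set by C3 of T (a nucleophile enters the C4 cation trans to the C3 ester, which also bridges the cation). C2, C3 and C4 of M have no controlling neighbour if ring C of M is built late, since the nearest chirality sits in T and L several bonds away, so their absolute sense must come from a reagent. The molecule carries eighteen phenols (catechol and pyrogallol groups that oxidise in air and base), two aryl esters that do not survive hydroxide or alkoxide, and two interflavan bonds that ionise in strong acid, so one protecting group removable under neutral conditions and a mild endgame are required, and the 3-OH of L must stay distinct from the two esterified 3-oxygens. The feature that opens a different route is ring A of M, a benzene whose six positions are all different: C4a (carbon, leading to C4 of M), O5, C6 (carbon, C4 of T), O7, H8 and O8a. This alternation is what the thermal union of a 3-alkoxy-4-alkylcyclobutenone (through its vinylketene) with a 1-siloxyalkyne writes onto a new benzene ring, every substituent being placed by connectivity. The same reaction leaves O5 as a free phenol and O8a as a silyl ether, so the two oxygens that flank C4a, which decide whether T finishes at C6 or at C8 once ring C is closed, are told apart from the moment the ring exists.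

## Retrosynthesis

**37 to 36.** The first cut removes protecting groups only: the nineteen benzyl–oxygen bonds of nonadecabenzyl ether 36. Benzyl is chosen over acyl or silyl protection because it covers phenols and the 3-OH of L alike, survives organolithiums, fluoride and heat, and leaves under neutral hydrogenolysis that spares both gallates. The forward step must be exhaustive without cleaving the benzylic C2–O1 bonds or the interflavan bonds.

**36 to diol 31 and enol gallate 34.** The bonds O1–C2 and C3–C4 of M are cut, which removes ring C of M with its three stereocentres; 31 is the precursor of o-quinone methide 35 and 34 is a Z-enol ester. The neighbouring cut, C4 of M to C8 of L, has better precedent, but it would leave a T–M unit that must first be joined 4→6 against the C8 preference and then ionised at C4 next to its own nucleophilic ring positions. The chosen cut delivers C2, C3, ring B and the second gallate in one two-step building block. The forward reaction must bond the oxygen-bearing carbon of 34 to C4, keep the Z geometry (2,3-cis), place the ester trans to the aryl of L (3,4-trans) and choose one face of 35.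

**31 to 30 to 29.** No skeletal bond is cut. Phenol 29 has O5 free and O8a silylated; benzylation of O5 (30) and removal of both silyl groups (31) make O8a the only oxygen that can close ring C, and this is where the 4→6 linkage is fixed. The forward steps must alkylate a phenol flanked by two large groups and must not disturb the esters.

**29 to cyclobutenone 14 and siloxyalkyne 25 (key disconnection).** Three bonds of ring A of M are cut: C4a–C5, C5–C6 and C8–C8a. Against the neighbouring cut of the single T C4–M C6 bond, which leads back to a Friedel–Crafts reaction with the wrong regiochemical bias, this cut makes the position of T a matter of which atom carries it in 14. The trimer-sized phenol falls into two halves of similar weight, each derived from one pool flavan-3-ol. The forward reaction needs thermal opening of a 3-alkoxy-4-alkylcyclobutenone, regioselective ketene–alkyne [2+2] addition at a hindered alkyne carbon, and tolerance of benzyl ethers, silyl ethers and the gallate at about 100 °C.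

**14 to acid 7 and ynol ether 11, and 7 back to 1.** The four-membered ring is cut at its two bonds to the alkyne carbons, giving ketene 13 (from 7 through acid chloride 12) and benzyl ethynyl ether 11, which comes from trichloroethylene 8. Acid 7 comes from methyl ester 6, and 6 from cutting the C4–CH2 bond: an acetate enolate equivalent adds to the C4 cation of gallate 5 from the β face. Gallate 5 is the ester of alcohol 3 with acid 4, and 3 arises by C4 oxidation of tetrabenzyl ether 2 of (−)-epicatechin 1. Every step here is a standard one of flavan chemistry except the cycloaddition, which asks that the aldoketene be trapped faster than it dimerises.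

**25 back to 15.** The ynol oxygen is removed to give terminal alkyne 22. The propargylic C–C bond of alcohol 21 is cut to aldehyde 20, which comes from bromide 18 (through aryllithium 19) and 18 from pentabenzyl ether 17 of (+)-catechin 15. Bromination must select C8, which is the innate preference of this ring and here works in favour of the plan.

**34 to alkyne 33 and acid 4.** The enol ester C–O bond is cut; anti-Markovnikov addition of 4 to 33 gives the Z isomer, and 33 is the one-carbon homologue of aldehyde 32.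

## Roads not taken

**Alternative 1:** The cut is the C6–C7 bond of ring A of M, the ring being written as a triketide masked in pyranone A1, which carries the upper unit (as its 3-silyl ether) on the methylene that becomes C6. In the forward step alkoxide opens the lactone of A1 and the carbanion at the flavan-bearing carbon closes onto the liberated ester carbonyl, giving resorcinol allyl ether A2 after aromatisation.
- Merits: ordinary carbonyl chemistry, no strained ring, no heat-sensitive ynol ether, and a cheap pyranone. The allyl group can later supply C2–C4 of M, so that C2 and C3 of M would be set by well-known reagent control (asymmetric dihydroxylation) and L could be added by the classical trans-selective C4 arylation. In stereocontrol of M this road is better than the chosen one.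
- Weak points: A2 has two equivalent hydroxyls beside the carbon that bears T, and after the allyl group has moved to carbon the choice between O5 and O8a for ring closure rests on a steric bias only. The alkoxide step excludes the gallate, which must be put on T later. M still has to be built over many steps and then oxidised at C4 in the presence of the doubly benzylic C4–H of T.
- Comparison: the chosen plan sets against the better stereochemical precedent of this road a regiochemistry that is fixed by connectivity (phenol 29 has O5 and O8a differentiated), the joining of T and L in the ring-forming step, and a route about half as long.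

**Alternative 2:** The cuts are the two C2–aryl bonds of T and M. In the forward step two equivalents of aryllithium A4 add to the two lactone carbonyls of bis-lactone A3 and the adducts are reduced in the same flask with Et3SiH and BF3·OEt2 to bis(silyl ether) A5.
- Merits: both catechol rings come from one simple reagent at the end, and C2 is set by hydride delivery to a cyclic oxocarbenium ion, a reaction type with more precedent than the cycloaddition of step 19. For the C2 centres alone this road is the safer one.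
- Weak points: A3 already contains both interflavan bonds and the 4→6 regiochemistry, so the real problem is only moved. BF3·OEt2 with a hydride donor threatens the acid-labile interflavan bonds by ionisation and reduction. The C3 hydrogens next to the lactone carbonyls are exposed to the basic aryllithium. Hydride must enter syn to the pseudo-axial C4 aryl group to give 2,3-cis. Two silyl ethers must afterwards be exchanged for gallates.
- Comparison: against its better precedent for C2 the chosen plan sets a solution of the regiochemical problem, gallates that are in place from the start, and three ring-C centres made in one operation.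

**Alternative 3:** The cuts are C4–C4a and O1–C2 of M, with ring A of M carried as cyclohexanedione A6. In the forward step A6 adds through its C2 to the β-carbon of enone A7 and the enol oxygen condenses on the ketone, closing ring C as the 4H-pyran of tetrahydrochromenone A8.
- Merits: a robust Michael addition and cyclodehydration with catalytic asymmetric variants, so that C4 of M could be set by a catalyst without passing through the crowded diaryl cation. The dione also distinguishes C6 (next to a carbonyl) from C8. For C4 this road is better founded than step 19.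
- Weak points: ring A must be aromatised afterwards in a molecule full of benzyl ethers and an enol ether. T must still be attached at C6, by alkylation of an enolate or, after aromatisation, by the same biased Friedel–Crafts reaction. The C2=C3 enol ether must be turned into the 2,3-cis ester, whereas hydroboration would give 2,3-trans, so an oxidation–reduction detour is needed.
- Comparison: the chosen plan sets against the cleaner C4 control of this road a ring A that arrives aromatic with T and all three oxygens already placed and differentiated, and a ring C that arrives at the right oxidation level with its gallate.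

Key step: step 14

## Remarks on the chemistry

- 3,4,5-Tris(benzyloxy)benzoic acid 4 (the perbenzylated form of gallic acid), 3,4-bis(benzyloxy)benzaldehyde 32 and trichloroethylene 8 are taken as commercial, like 1 and 15.
- The sp3 ring carbon of 14, 27 and the carbinol carbon of 21–25, 27–31 are carried as mixtures of epimers (no descriptor in the SMILES), because both are erased later, the first in the ring opening of 14 and the second in quinone methide 35. The geometry of the exocyclic double bond of 35 is left open.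
- Shorthand in names: "T residue" is (2R,3R)-5,7-bis(benzyloxy)-2-[3,4-bis(benzyloxy)phenyl]-3-[3,4,5-tris(benzyloxy)benzoyloxy]chroman-4-yl, bonded through C4 on the β face (trans to the C3 ester). "L residue" is (2R,3S)-3,5,7-tris(benzyloxy)-2-[3,4-bis(benzyloxy)phenyl]chroman-8-yl. "4β" means trans to the oxygen at C3.

## Steps

Step 1
Reactants: 1 (−)-epicatechin
Product: 2 5,7,3',4'-tetra-O-benzylepicatechin
Conditions: BnBr (4.4 equiv), K2CO3, DMF, 0 °C → rt
Reagents that add atoms: benzyl bromide, BrCc1ccccc1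
Why: Williamson etherification; carbonate deprotonates only the four phenols, so the secondary 3-OH stays free for the ester of step 3.

Step 2
Reactants: 2 5,7,3',4'-tetra-O-benzylepicatechin
Product: 3 4β-(2-ethoxyethoxy)-5,7,3',4'-tetra-O-benzylepicatechin
Conditions: DDQ, 2-ethoxyethanol, CH2Cl2, rt
Reagents that add atoms: 2-ethoxyethanol, CCOCCO
Why: Benzylic oxidation by DDQ: hydride abstraction from C4 gives the cation stabilised by O5 and O7, which the alcohol captures trans to the 3-OH; the configuration of this centre is of no consequence because C4 is ionised again in step 4.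

Step 3
Reactants: 3 4β-(2-ethoxyethoxy)-5,7,3',4'-tetra-O-benzylepicatechin; 4 3,4,5-tris(benzyloxy)benzoic acid
Product: 5 4β-(2-ethoxyethoxy)-5,7,3',4'-tetra-O-benzylepicatechin 3-O-[3,4,5-tris(benzyloxy)benzoate]
Conditions: DCC, DMAP, CH2Cl2, rt
Reagents that add atoms: none
Why: Steglich esterification of the axial 3-OH under neutral conditions that leave the acid-labile C4 ether alone.

Step 4
Reactants: 5 4β-(2-ethoxyethoxy)-5,7,3',4'-tetra-O-benzylepicatechin 3-O-[3,4,5-tris(benzyloxy)benzoate]
Product: 6 methyl (T residue)acetate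
Conditions: CH2=C(OMe)OTBS (3 equiv), TMSOTf (0.2 equiv), CH2Cl2, −78 → −40 °C
Reagents that add atoms: 1-(tert-butyldimethylsiloxy)-1-methoxyethene, C=C(OC)O[Si](C)(C)C(C)(C)C
Why: Mukaiyama-type SN1 alkylation of the C4 cation; the neighbouring ester carbonyl bridges the cation on the α face, so the silyl ketene acetal enters from the β face and sets C4 trans to O3.

Step 5
Reactants: 6 methyl (T residue)acetate
Product: 7 (T residue)acetic acid
Conditions: Me3SnOH, ClCH2CH2Cl, 80 °C; then 5% aq. HCl wash
Reagents that add atoms: trimethyltin hydroxide, C[Sn](C)(C)O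
Why: Trimethyltin hydroxide cleaves unhindered methyl esters under nearly neutral conditions, while the secondary, doubly flanked galloyl ester is too hindered to react.

Step 6
Reactants: 8 trichloroethylene
Product: 11 benzyl ethynyl ether, via dichlorovinyl ether 9 (not isolated), via lithium benzyloxyacetylide 10 (not isolated)
Conditions: BnOH, KH, THF, 0 °C; 8, −78 °C → rt; n-BuLi (2.2 equiv), −78 → −40 °C; H2O, −78 °C; kept as a cold solution
Reagents that add atoms: benzyl alcohol, OCc1ccccc1
Why: Benzyl oxide replaces one chloride to give the (E)-dichlorovinyl ether, two equivalents of n-BuLi convert it to the lithium alkynyl ether by elimination and chlorine–lithium exchange, and protonation gives the ynol ether, which is used cold because benzyl alkynyl ethers rearrange on warming.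

Step 7
Reactants: 7 (T residue)acetic acid; 11 benzyl ethynyl ether
Product: 14 3-benzyloxy-4-(T residue)cyclobut-2-en-1-one, via acid chloride 12 (not isolated), via ketene 13 (not isolated)
Conditions: Me2C=C(Cl)NMe2, CH2Cl2, 0 °C → rt; then 11 (3 equiv), Et3N, CH2Cl2, 0 °C → rt
Reagents that add atoms: none
Why: Neutral acid chloride formation, dehydrochlorination to the aldoketene and ketene–ynol ether [2+2] cycloaddition; the terminal carbon of 11 bonds to the ketene carbonyl carbon, which places the benzyloxy group at C3 and the T residue at C4, and the new sp3 centre is formed unselectively and is erased in step 14.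

Step 8
Reactants: 15 (+)-catechin
Product: 17 3,5,7,3',4'-penta-O-benzylcatechin, via 5,7,3',4'-tetra-O-benzylcatechin 16 (not isolated)
Conditions: BnBr, K2CO3, DMF, rt; then NaH, BnBr, 0 °C → rt
Reagents that add atoms: benzyl bromide, BrCc1ccccc1
Why: Williamson etherification in two stages, carbonate for the phenols and then hydride for the 3-OH, which limits C-benzylation of the phloroglucinol ring.

Step 9
Reactants: 17 3,5,7,3',4'-penta-O-benzylcatechin
Product: 18 8-bromo-3,5,7,3',4'-penta-O-benzylcatechin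
Conditions: NBS, CH2Cl2, −78 °C → rt
Reagents that add atoms: N-bromosuccinimide, O=C1CCC(=O)N1Br
Why: Electrophilic aromatic bromination; with one equivalent the protected phloroglucinol ring reacts at C8, its most nucleophilic position.

Step 10
Reactants: 18 8-bromo-3,5,7,3',4'-penta-O-benzylcatechin
Product: 20 8-formyl-3,5,7,3',4'-penta-O-benzylcatechin, via aryllithium 19 (not isolated)
Conditions: n-BuLi, THF, −78 °C; DMF, −78 → 0 °C; H2O
Reagents that add atoms: N,N-dimethylformamide, CN(C)C=O
Why: Bromine–lithium exchange is faster than benzylic deprotonation at −78 °C, and the aryllithium is formylated by DMF.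

Step 11
Reactants: 20 8-formyl-3,5,7,3',4'-penta-O-benzylcatechin
Product: 21 1-(L residue)prop-2-yn-1-ol
Conditions: HC≡CMgBr, THF, 0 °C → rt; H2O
Reagents that add atoms: ethynylmagnesium bromide, C#C[Mg]Br
Why: Grignard addition to the aldehyde; the carbinol centre is formed unselectively and is erased in step 19.

Step 12
Reactants: 21 1-(L residue)prop-2-yn-1-ol
Product: 22 tert-butyl[1-(L residue)prop-2-yn-1-yloxy]dimethylsilane
Conditions: TBSOTf, 2,6-lutidine, CH2Cl2, 0 °C
Reagents that add atoms: tert-butyldimethylsilyl trifluoromethanesulfonate, CC(C)(C)[Si](C)(C)OS(=O)(=O)C(F)(F)F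
Why: Silylation of the hindered secondary alcohol with the silyl triflate; the silyl ether survives base and heat and leaves with fluoride in step 16.

Step 13
Reactants: 22 tert-butyl[1-(L residue)prop-2-yn-1-yloxy]dimethylsilane
Product: 25 1-(tert-butyldimethylsiloxy)-1-(L residue)-3-(triisopropylsiloxy)prop-2-yne, via lithium acetylide 23 (not isolated), via lithium ynolate 24 (not isolated)
Conditions: n-BuLi, THF, −78 °C; t-BuOOLi (from t-BuOOH, LiN(SiMe3)2), −78 → 0 °C; TIPSOTf, −78 °C → rt
Reagents that add atoms: lithium tert-butyl peroxide, CC(C)(C)OO[Li]; triisopropylsilyl trifluoromethanesulfonate, CC(C)[Si](C(C)C)(C(C)C)OS(=O)(=O)C(F)(F)F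
Why: Oxidation of an alkynyllithium by lithium tert-butyl peroxide (transfer of electrophilic oxygen) gives the ynolate, which the bulky silyl triflate silylates on oxygen; the triisopropylsilyl ynol ether resists the thermal silyl shift to a silylketene.

Step 14
Reactants: 14 3-benzyloxy-4-(T residue)cyclobut-2-en-1-one; 25 1-(tert-butyldimethylsiloxy)-1-(L residue)-3-(triisopropylsiloxy)prop-2-yne
Product: 29 5-benzyloxy-2-[(tert-butyldimethylsiloxy)(L residue)methyl]-6-(T residue)-3-(triisopropylsiloxy)phenol, via vinylketene 26 (not isolated), via vinylcyclobutenone 27 (not isolated), via dienylketene 28 (not isolated)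
Conditions: 25 (1.2 equiv), PhMe (0.1 M), 80 °C then 110 °C, Ar
Reagents that add atoms: none
Why: Danheiser benzannulation; the closest known reaction type is the thermal union of cyclobutenones with 1-siloxyalkynes to resorcinol monosilyl ethers, applied here to a large 3-alkoxy-4-alkyl cyclobutenone. On heating, 14 opens by four-electron conrotatory ring opening, the T residue turning outward, to vinylketene 26; the alkyne carbon of 25 that is β to oxygen bonds to the ketene carbonyl carbon and the siloxy-bearing carbon to the ketene α-carbon in a [2+2] cycloaddition (bonds C4a–C5 and C8–C8a of M), giving vinylcyclobutenone 27. A second four-electron ring opening gives dienylketene 28, and ring A of M closes by six-electron disrotatory electrocyclisation onto the ketene carbon (bond C5–C6), followed by tautomerisation to phenol 29. No stereocentre is formed: the epimeric sp3 carbon of 14 becomes aromatic C6, and the carbinol carbon and all centres of T and L are untouched. The one selectivity needed is the orientation of the [2+2] step, and the polarised ynol silyl ether secures it, so that O5 (free OH) comes from the ketene carbonyl, C6 with T and O7 from the cyclobutenone, and C4a and the silylated O8a from the alkyne; no pathway can place T next to C8a. Because the ring opening of 14 is reversible, the stationary concentration of 26 stays low, which holds back ketene dimerisation while the hindered alkyne adds.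

Step 15
Reactants: 29 5-benzyloxy-2-[(tert-butyldimethylsiloxy)(L residue)methyl]-6-(T residue)-3-(triisopropylsiloxy)phenol
Product: 30 1,5-bis(benzyloxy)-2-[(tert-butyldimethylsiloxy)(L residue)methyl]-6-(T residue)-3-(triisopropylsiloxy)benzene
Conditions: BnBr, K2CO3, n-Bu4NI (cat.), DMF (dry), rt
Reagents that add atoms: benzyl bromide, BrCc1ccccc1
Why: Williamson etherification of the only free phenol (O5 of M); this leaves the still silylated O8a as the one oxygen able to close ring C, which fixes T at C6 and not at C8.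

Step 16
Reactants: 30 1,5-bis(benzyloxy)-2-[(tert-butyldimethylsiloxy)(L residue)methyl]-6-(T residue)-3-(triisopropylsiloxy)benzene
Product: 31 3,5-bis(benzyloxy)-2-[hydroxy(L residue)methyl]-4-(T residue)phenol
Conditions: TBAF (3 equiv), AcOH (3 equiv), THF, 0 °C → rt; product used crude
Reagents that add atoms: none
Why: Fluoride cleaves the aryl triisopropylsilyl ether and the secondary tert-butyldimethylsilyl ether; acetic acid keeps the medium from becoming basic enough to harm the gallate or to ionise the sensitive carbinol early.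

Step 17
Reactants: 32 3,4-bis(benzyloxy)benzaldehyde
Product: 33 1,2-bis(benzyloxy)-4-ethynylbenzene
Conditions: MeC(O)C(N2)P(O)(OMe)2, K2CO3, MeOH, rt
Reagents that add atoms: dimethyl (1-diazo-2-oxopropyl)phosphonate, COP(=O)(OC)C(=[N+]=[N-])C(C)=O
Why: Ohira–Bestmann variant of the Seyferth–Gilbert homologation, which turns the aldehyde into the terminal alkyne under mild base.

Step 18
Reactants: 33 1,2-bis(benzyloxy)-4-ethynylbenzene; 4 3,4,5-tris(benzyloxy)benzoic acid
Product: 34 (Z)-2-[3,4-bis(benzyloxy)phenyl]ethenyl 3,4,5-tris(benzyloxy)benzoate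
Conditions: [RuCl2(p-cymene)]2 (1 mol %), P(4-ClC6H4)3 (3 mol %), DMAP (4 mol %), PhMe, 60 °C
Reagents that add atoms: none
Why: Ruthenium-catalysed anti-Markovnikov addition of a carboxylic acid to a terminal alkyne through a vinylidene complex; the carboxylate adds trans, which gives the Z-enol ester.

Step 19
Reactants: 31 3,5-bis(benzyloxy)-2-[hydroxy(L residue)methyl]-4-(T residue)phenol; 34 (Z)-2-[3,4-bis(benzyloxy)phenyl]ethenyl 3,4,5-tris(benzyloxy)benzoate
Product: 36 nonadeca-O-benzyl ether of 37, via o-quinone methide 35 (not isolated)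
Conditions: crude 31, 34 (3 equiv), (R)-TRIP [(R)-3,3'-bis(2,4,6-triisopropylphenyl)-1,1'-binaphthyl-2,2'-diyl hydrogen phosphate] (10 mol %), 5 Å MS, CH2Cl2, 0 °C → rt
Reagents that add atoms: none
Why: Proposed new method: acid-promoted loss of water from 31 gives o-quinone methide 35, whose methide carbon (C4 of M) is attacked by the oxygen-bearing carbon of 34, because the 3,4-dialkoxyphenyl group and not the acyloxy group stabilises the developing charge, so that C3–C4 and O1–C2 form with flavan-3-ol regiochemistry in an inverse-demand oxa-[4+2] cycloaddition; the closest known reaction type is the phosphoric-acid-catalysed chroman synthesis from o-hydroxybenzhydrols and styrenes. The Z geometry of 34 is carried suprafacially into the 2,3-cis relation, and C3 and C4 should come out trans because the galloyloxy group and the doubly ortho-substituted aryl of L avoid each other along the forming C3–C4 bond. The face of 35 that is attacked, and with it the absolute configuration of the three new centres, is assigned to the chiral phosphate bound to the carbonyl oxygen of 35 (the antipodal acid is to be used if the induced sense is the opposite).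

Step 20
Reactants: 36 nonadeca-O-benzyl ether of 37
Product: 37 target
Conditions: H2 (1 atm), Pd(OH)2/C, THF–MeOH–H2O, rt
Reagents that add atoms: none
Why: Hydrogenolysis of all nineteen benzyl ethers under neutral conditions, which spare the gallate esters, the interflavan bonds and every stereocentre.

## Compound list

1 | (−)-epicatechin, (2R,3R)-2-(3,4-dihydroxyphenyl)chromane-3,5,7-triol | O[C@@H]1Cc2c(O)cc(O)cc2O[C@@H]1c1ccc(O)c(O)c1 | starting material
2 | 5,7,3',4'-tetra-O-benzylepicatechin (3-OH free) | O[C@@H]1Cc2c(OCc5ccccc5)cc(OCc5ccccc5)cc2O[C@@H]1c1ccc(OCc5ccccc5)c(OCc5ccccc5)c1 | intermediate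
3 | 4β-(2-ethoxyethoxy)-5,7,3',4'-tetra-O-benzylepicatechin (C4 ether trans to the 3-OH) | O[C@@H]1[C@@H](OCCOCC)c2c(OCc5ccccc5)cc(OCc5ccccc5)cc2O[C@@H]1c1ccc(OCc5ccccc5)c(OCc5ccccc5)c1 | intermediate
4 | 3,4,5-tris(benzyloxy)benzoic acid | OC(=O)c1cc(OCc5ccccc5)c(OCc5ccccc5)c(OCc5ccccc5)c1 | starting material
5 | 4β-(2-ethoxyethoxy)-5,7,3',4'-tetra-O-benzylepicatechin 3-O-[3,4,5-tris(benzyloxy)benzoate] | O=C(O[C@@H]1[C@@H](OCCOCC)c2c(OCc5ccccc5)cc(OCc5ccccc5)cc2O[C@@H]1c1ccc(OCc5ccccc5)c(OCc5ccccc5)c1)c1cc(OCc5ccccc5)c(OCc5ccccc5)c(OCc5ccccc5)c1 | intermediate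
6 | methyl (T residue)acetate (4β-CH2CO2Me, trans to the C3 ester) | O=C(O[C@@H]1[C@@H](CC(=O)OC)c2c(OCc5ccccc5)cc(OCc5ccccc5)cc2O[C@@H]1c1ccc(OCc5ccccc5)c(OCc5ccccc5)c1)c1cc(OCc5ccccc5)c(OCc5ccccc5)c(OCc5ccccc5)c1 | intermediate
7 | (T residue)acetic acid | O=C(O[C@@H]1[C@@H](CC(=O)O)c2c(OCc5ccccc5)cc(OCc5ccccc5)cc2O[C@@H]1c1ccc(OCc5ccccc5)c(OCc5ccccc5)c1)c1cc(OCc5ccccc5)c(OCc5ccccc5)c(OCc5ccccc5)c1 | intermediate
8 | trichloroethylene | ClC=C(Cl)Cl | starting material
9 | benzyl (E)-1,2-dichloroethenyl ether | Cl/C=C(/Cl)OCc1ccccc1 | intermediate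
10 | lithium benzyloxyacetylide | [Li]C#COCc1ccccc1 | intermediate
11 | benzyl ethynyl ether (benzyloxyacetylene) | C#COCc1ccccc1 | intermediate
12 | (T residue)acetyl chloride | O=C(O[C@@H]1[C@@H](CC(=O)Cl)c2c(OCc5ccccc5)cc(OCc5ccccc5)cc2O[C@@H]1c1ccc(OCc5ccccc5)c(OCc5ccccc5)c1)c1cc(OCc5ccccc5)c(OCc5ccccc5)c(OCc5ccccc5)c1 | intermediate
13 | (T residue)ketene, 2-(T residue)ethen-1-one | O=C(O[C@@H]1[C@@H](C=C=O)c2c(OCc5ccccc5)cc(OCc5ccccc5)cc2O[C@@H]1c1ccc(OCc5ccccc5)c(OCc5ccccc5)c1)c1cc(OCc5ccccc5)c(OCc5ccccc5)c(OCc5ccccc5)c1 | intermediate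
14 | 3-benzyloxy-4-(T residue)cyclobut-2-en-1-one (epimers at the sp3 ring carbon) | O=C(O[C@@H]1[C@@H](C2C(=O)C=C2OCc5ccccc5)c2c(OCc5ccccc5)cc(OCc5ccccc5)cc2O[C@@H]1c1ccc(OCc5ccccc5)c(OCc5ccccc5)c1)c1cc(OCc5ccccc5)c(OCc5ccccc5)c(OCc5ccccc5)c1 | intermediate
15 | (+)-catechin, (2R,3S)-2-(3,4-dihydroxyphenyl)chromane-3,5,7-triol | O[C@H]1Cc2c(O)cc(O)cc2O[C@@H]1c1ccc(O)c(O)c1 | starting material
16 | 5,7,3',4'-tetra-O-benzylcatechin (3-OH free) | O[C@H]1Cc2c(OCc5ccccc5)cc(OCc5ccccc5)cc2O[C@@H]1c1ccc(OCc5ccccc5)c(OCc5ccccc5)c1 | intermediate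
17 | 3,5,7,3',4'-penta-O-benzylcatechin | c1c(OCc5ccccc5)cc(OCc5ccccc5)c2c1O[C@H](c1ccc(OCc5ccccc5)c(OCc5ccccc5)c1)[C@@H](OCc5ccccc5)C2 | intermediate
18 | 8-bromo-3,5,7,3',4'-penta-O-benzylcatechin | Brc1c(OCc5ccccc5)cc(OCc5ccccc5)c2c1O[C@H](c1ccc(OCc5ccccc5)c(OCc5ccccc5)c1)[C@@H](OCc5ccccc5)C2 | intermediate
19 | 8-lithio-3,5,7,3',4'-penta-O-benzylcatechin | [Li]c1c(OCc5ccccc5)cc(OCc5ccccc5)c2c1O[C@H](c1ccc(OCc5ccccc5)c(OCc5ccccc5)c1)[C@@H](OCc5ccccc5)C2 | intermediate
20 | 8-formyl-3,5,7,3',4'-penta-O-benzylcatechin | O=Cc1c(OCc5ccccc5)cc(OCc5ccccc5)c2c1O[C@H](c1ccc(OCc5ccccc5)c(OCc5ccccc5)c1)[C@@H](OCc5ccccc5)C2 | intermediate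
21 | 1-(L residue)prop-2-yn-1-ol (carbinol epimers) | C#CC(O)c1c(OCc5ccccc5)cc(OCc5ccccc5)c2c1O[C@H](c1ccc(OCc5ccccc5)c(OCc5ccccc5)c1)[C@@H](OCc5ccccc5)C2 | intermediate
22 | tert-butyl[1-(L residue)prop-2-yn-1-yloxy]dimethylsilane | C#CC(O[Si](C)(C)C(C)(C)C)c1c(OCc5ccccc5)cc(OCc5ccccc5)c2c1O[C@H](c1ccc(OCc5ccccc5)c(OCc5ccccc5)c1)[C@@H](OCc5ccccc5)C2 | intermediate
23 | lithium acetylide of 22 | [Li]C#CC(O[Si](C)(C)C(C)(C)C)c1c(OCc5ccccc5)cc(OCc5ccccc5)c2c1O[C@H](c1ccc(OCc5ccccc5)c(OCc5ccccc5)c1)[C@@H](OCc5ccccc5)C2 | intermediate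
24 | lithium 3-(tert-butyldimethylsiloxy)-3-(L residue)prop-1-yn-1-olate (ynolate) | [Li]OC#CC(O[Si](C)(C)C(C)(C)C)c1c(OCc5ccccc5)cc(OCc5ccccc5)c2c1O[C@H](c1ccc(OCc5ccccc5)c(OCc5ccccc5)c1)[C@@H](OCc5ccccc5)C2 | intermediate
25 | 1-(tert-butyldimethylsiloxy)-1-(L residue)-3-(triisopropylsiloxy)prop-2-yne | CC(C)[Si](C(C)C)(C(C)C)OC#CC(O[Si](C)(C)C(C)(C)C)c1c(OCc5ccccc5)cc(OCc5ccccc5)c2c1O[C@H](c1ccc(OCc5ccccc5)c(OCc5ccccc5)c1)[C@@H](OCc5ccccc5)C2 | intermediate
26 | vinylketene, 3-benzyloxy-4-(T residue)buta-1,3-dien-1-one (T residue cis to the benzyloxy group) | O=C(O[C@@H]1[C@@H](/C=C(OCc5ccccc5)/C=C=O)c2c(OCc5ccccc5)cc(OCc5ccccc5)cc2O[C@@H]1c1ccc(OCc5ccccc5)c(OCc5ccccc5)c1)c1cc(OCc5ccccc5)c(OCc5ccccc5)c(OCc5ccccc5)c1 | intermediate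
27 | 4-[1-benzyloxy-2-(T residue)ethenyl]-2-[(tert-butyldimethylsiloxy)(L residue)methyl]-3-(triisopropylsiloxy)cyclobut-2-en-1-one | O=C(O[C@@H]1[C@@H](/C=C(OCc5ccccc5)/C2C(=O)C(C(O[Si](C)(C)C(C)(C)C)c3c(OCc5ccccc5)cc(OCc5ccccc5)c4c3O[C@H](c3ccc(OCc5ccccc5)c(OCc5ccccc5)c3)[C@@H](OCc5ccccc5)C4)=C2O[Si](C(C)C)(C(C)C)C(C)C)c2c(OCc5ccccc5)cc(OCc5ccccc5)cc2O[C@@H]1c1ccc(OCc5ccccc5)c(OCc5ccccc5)c1)c1cc(OCc5ccccc5)c(OCc5ccccc5)c(OCc5ccccc5)c1 | intermediate
28 | dienylketene, 5-benzyloxy-2-[(tert-butyldimethylsiloxy)(L residue)methyl]-6-(T residue)-3-(triisopropylsiloxy)hexa-1,3,5-trien-1-one (C2 and C5 cis on the central double bond) | O=C(O[C@@H]1[C@@H](/C=C(OCc5ccccc5)/C=C(O[Si](C(C)C)(C(C)C)C(C)C)\C(=C=O)C(O[Si](C)(C)C(C)(C)C)c3c(OCc5ccccc5)cc(OCc5ccccc5)c4c3O[C@H](c3ccc(OCc5ccccc5)c(OCc5ccccc5)c3)[C@@H](OCc5ccccc5)C4)c2c(OCc5ccccc5)cc(OCc5ccccc5)cc2O[C@@H]1c1ccc(OCc5ccccc5)c(OCc5ccccc5)c1)c1cc(OCc5ccccc5)c(OCc5ccccc5)c(OCc5ccccc5)c1 | intermediate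
29 | 5-benzyloxy-2-[(tert-butyldimethylsiloxy)(L residue)methyl]-6-(T residue)-3-(triisopropylsiloxy)phenol (ring A of M; O5–H free, O8a silylated) | O=C(O[C@@H]1[C@@H](c2c(OCc5ccccc5)cc(O[Si](C(C)C)(C(C)C)C(C)C)c(C(O[Si](C)(C)C(C)(C)C)c3c(OCc5ccccc5)cc(OCc5ccccc5)c4c3O[C@H](c3ccc(OCc5ccccc5)c(OCc5ccccc5)c3)[C@@H](OCc5ccccc5)C4)c2O)c2c(OCc5ccccc5)cc(OCc5ccccc5)cc2O[C@@H]1c1ccc(OCc5ccccc5)c(OCc5ccccc5)c1)c1cc(OCc5ccccc5)c(OCc5ccccc5)c(OCc5ccccc5)c1 | intermediate
30 | 1,5-bis(benzyloxy)-2-[(tert-butyldimethylsiloxy)(L residue)methyl]-6-(T residue)-3-(triisopropylsiloxy)benzene | O=C(O[C@@H]1[C@@H](c2c(OCc5ccccc5)cc(O[Si](C(C)C)(C(C)C)C(C)C)c(C(O[Si](C)(C)C(C)(C)C)c3c(OCc5ccccc5)cc(OCc5ccccc5)c4c3O[C@H](c3ccc(OCc5ccccc5)c(OCc5ccccc5)c3)[C@@H](OCc5ccccc5)C4)c2OCc5ccccc5)c2c(OCc5ccccc5)cc(OCc5ccccc5)cc2O[C@@H]1c1ccc(OCc5ccccc5)c(OCc5ccccc5)c1)c1cc(OCc5ccccc5)c(OCc5ccccc5)c(OCc5ccccc5)c1 | intermediate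
31 | 3,5-bis(benzyloxy)-2-[hydroxy(L residue)methyl]-4-(T residue)phenol | O=C(O[C@@H]1[C@@H](c2c(OCc5ccccc5)cc(O)c(C(O)c3c(OCc5ccccc5)cc(OCc5ccccc5)c4c3O[C@H](c3ccc(OCc5ccccc5)c(OCc5ccccc5)c3)[C@@H](OCc5ccccc5)C4)c2OCc5ccccc5)c2c(OCc5ccccc5)cc(OCc5ccccc5)cc2O[C@@H]1c1ccc(OCc5ccccc5)c(OCc5ccccc5)c1)c1cc(OCc5ccccc5)c(OCc5ccccc5)c(OCc5ccccc5)c1 | intermediate
32 | 3,4-bis(benzyloxy)benzaldehyde | O=Cc1ccc(OCc5ccccc5)c(OCc5ccccc5)c1 | starting material
33 | 1,2-bis(benzyloxy)-4-ethynylbenzene | C#Cc1ccc(OCc5ccccc5)c(OCc5ccccc5)c1 | intermediate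
34 | (Z)-2-[3,4-bis(benzyloxy)phenyl]ethenyl 3,4,5-tris(benzyloxy)benzoate | O=C(O/C=C\c1ccc(OCc5ccccc5)c(OCc5ccccc5)c1)c1cc(OCc5ccccc5)c(OCc5ccccc5)c(OCc5ccccc5)c1 | intermediate
35 | o-quinone methide, 3,5-bis(benzyloxy)-6-[(L residue)methylidene]-4-(T residue)cyclohexa-2,4-dien-1-one | O=C(O[C@@H]1[C@@H](C2=C(OCc5ccccc5)C(=Cc3c(OCc5ccccc5)cc(OCc5ccccc5)c4c3O[C@H](c3ccc(OCc5ccccc5)c(OCc5ccccc5)c3)[C@@H](OCc5ccccc5)C4)C(=O)C=C2OCc5ccccc5)c2c(OCc5ccccc5)cc(OCc5ccccc5)cc2O[C@@H]1c1ccc(OCc5ccccc5)c(OCc5ccccc5)c1)c1cc(OCc5ccccc5)c(OCc5ccccc5)c(OCc5ccccc5)c1 | intermediate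
36 | nonadeca-O-benzyl ether of 37 (all eighteen phenols and the 3-OH of L benzylated; ring C of M 2,3-cis-3,4-trans) | O=C(O[C@@H]1[C@@H](c2c(OCc5ccccc5)cc3c(c2OCc5ccccc5)[C@H](c2c(OCc5ccccc5)cc(OCc5ccccc5)c4c2O[C@H](c2ccc(OCc5ccccc5)c(OCc5ccccc5)c2)[C@@H](OCc5ccccc5)C4)[C@@H](OC(=O)c2cc(OCc5ccccc5)c(OCc5ccccc5)c(OCc5ccccc5)c2)[C@@H](c2ccc(OCc5ccccc5)c(OCc5ccccc5)c2)O3)c2c(OCc5ccccc5)cc(OCc5ccccc5)cc2O[C@@H]1c1ccc(OCc5ccccc5)c(OCc5ccccc5)c1)c1cc(OCc5ccccc5)c(OCc5ccccc5)c(OCc5ccccc5)c1 | intermediate
37 | target | O=C(O[C@@H]1[C@@H](c2c(O)cc3c(c2O)[C@H](c2c(O)cc(O)c4c2O[C@H](c2ccc(O)c(O)c2)[C@@H](O)C4)[C@@H](OC(=O)c2cc(O)c(O)c(O)c2)[C@@H](c2ccc(O)c(O)c2)O3)c2c(O)cc(O)cc2O[C@@H]1c1ccc(O)c(O)c1)c1cc(O)c(O)c(O)c1 | target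

## Step count and uncertain steps

Total step count: 20.
Longest linear sequence: 11 steps (steps 1, 2, 3, 4, 5, 7, 14, 15, 16, 19, 20 from 1; the branch from 15 through steps 8–13 is equally long).

**Step 19 (the step that goes beyond known chemistry).** The most likely failures are attack on both faces of 35 with little discrimination, or a stepwise ionic addition in which the C2–C3 bond rotates before ring closure. The methide carbon lies between two doubly ortho-substituted, strongly donating rings, which makes it a crowded and stabilised electrophile, and the resident chirality is remote. Friedel–Crafts capture of the cation by free ring-A positions would compete.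

Fallback, from 3 back to 37, using only known Lewis-acid arylations of C4 cations with a bromine cap at C8 of M to force the 4→6 bond:
- NBS (CH2Cl2, −78 °C) converts 3 to 8-bromo-4β-(2-ethoxyethoxy)-5,7,3',4'-tetra-O-benzylepicatechin F1.
- 2,6-Dimethylbenzenethiol and BF3·OEt2 replace the C4 ether by sulfur, trans to O3, giving 8-bromo-4β-(2,6-dimethylphenylthio)-5,7,3',4'-tetra-O-benzylepicatechin F2.
- Esterification with 4 (DCC, DMAP) gives its 3-O-[3,4,5-tris(benzyloxy)benzoate] F3.
- BF3·OEt2 ionises 5 in the presence of an excess of F3, whose only free ring-A position is C6, and gives the 4β→6 dimer sulfide F4 with the sulfide intact.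
- The sulfide is activated with I2 and Ag2O in the presence of an excess of 17, whose C8 adds trans to the ester of M, giving the 8-bromo analogue of 36, F5.
- Hydrogenolysis (H2, Pd(OH)2/C, Et3N) removes the bromine with the benzyl groups and returns to the route at 37.

**Step 14 (key step).** The most likely failure is slow [2+2] addition at the alkyne carbon that carries the crowded carbinol, so that vinylketene 26 oligomerises or the ynol silyl ether suffers thermal silyl migration to a silylketene before it is consumed. The 3-alkoxy group also raises the temperature needed for ring opening.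

Fallback, from 14 back to 30, taking L off the alkyne:
- Commercial 3,3-diethoxyprop-1-yne is oxidised and silylated as in step 13 to 3,3-diethoxy-1-(triisopropylsiloxy)prop-1-yne F6.
- F6 is heated with 14 to give 5-benzyloxy-2-(diethoxymethyl)-6-(T residue)-3-(triisopropylsiloxy)phenol F7.
- Benzylation as in step 15 gives the benzyl ether acetal F8, and aqueous acetic acid releases 2,4-bis(benzyloxy)-3-(T residue)-6-(triisopropylsiloxy)benzaldehyde F9.
- One equivalent of aryllithium 19 (from 18 as in step 10) is added at −78 °C, where the aldehyde is far more electrophilic than the hindered galloyl ester, and the alkoxide is silylated in the flask with TBSOTf, which gives 30.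

**Step 7.** The most likely failure is that sigmatropic rearrangement of the benzyl ynol ether 11, which sets in near room temperature, and dimerisation of aldoketene 13 outrun the cycloaddition.

Fallback, from 12 back to 14, replacing the ynol ether by a ketene acetal:
- Ketene 13, generated from 12 and Et3N as before, is trapped by 1,1-bis(benzyloxy)ethene F10 (the benzyl analogue of the common ketene diethyl acetal, made by dehydrobromination of the bromoacetal with t-BuOK) in the classical ketene–ketene acetal [2+2] cycloaddition to give 3,3-bis(benzyloxy)-2-(T residue)cyclobutanone F11.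
- Loss of benzyl alcohol toward the unsubstituted, kinetically more acidic methylene (Et3N or silica) gives 14.

**Step 13.** The most likely failures are β-elimination of silanolate from ynolate 24, whose carbanionic carbon is next to the siloxy-bearing carbinol carbon, and incomplete oxygen transfer to the hindered acetylide 23.

Fallback, from 18 back to 25, by Kowalski ester homologation:
- Aryllithium 19 (from 18) is added to ethyl glyoxylate at −78 °C to give ethyl 2-hydroxy-2-(L residue)acetate F12.
- TBSOTf and 2,6-lutidine give its silyl ether, ethyl 2-(tert-butyldimethylsiloxy)-2-(L residue)acetate F13.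
- Dibromomethyllithium (CH2Br2, lithium 2,2,6,6-tetramethylpiperidide, −78 °C) followed by n-BuLi and warming rearranges the adduct to ynolate 24 at low temperature, and TIPSCl silylates it to 25.

## Further compounds

F1 | step 19 | 8-bromo-4β-(2-ethoxyethoxy)-5,7,3',4'-tetra-O-benzylepicatechin | O[C@@H]1[C@@H](OCCOCC)c2c(OCc5ccccc5)cc(OCc5ccccc5)c(Br)c2O[C@@H]1c1ccc(OCc5ccccc5)c(OCc5ccccc5)c1
F2 | step 19 | 8-bromo-4β-(2,6-dimethylphenylthio)-5,7,3',4'-tetra-O-benzylepicatechin | O[C@@H]1[C@@H](Sc3c(C)cccc3C)c2c(OCc5ccccc5)cc(OCc5ccccc5)c(Br)c2O[C@@H]1c1ccc(OCc5ccccc5)c(OCc5ccccc5)c1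
F3 | step 19 | 8-bromo-4β-(2,6-dimethylphenylthio)-5,7,3',4'-tetra-O-benzylepicatechin 3-O-[3,4,5-tris(benzyloxy)benzoate] | O=C(O[C@@H]1[C@@H](Sc3c(C)cccc3C)c2c(OCc5ccccc5)cc(OCc5ccccc5)c(Br)c2O[C@@H]1c1ccc(OCc5ccccc5)c(OCc5ccccc5)c1)c1cc(OCc5ccccc5)c(OCc5ccccc5)c(OCc5ccccc5)c1
F4 | step 19 | perbenzylated epicatechin gallate-(4β→6)-[8-bromo-4β-(2,6-dimethylphenylthio)epicatechin gallate] | O=C(O[C@@H]1[C@@H](c2c(OCc5ccccc5)c(Br)c3c(c2OCc5ccccc5)[C@H](Sc4c(C)cccc4C)[C@@H](OC(=O)c2cc(OCc5ccccc5)c(OCc5ccccc5)c(OCc5ccccc5)c2)[C@@H](c2ccc(OCc5ccccc5)c(OCc5ccccc5)c2)O3)c2c(OCc5ccccc5)cc(OCc5ccccc5)cc2O[C@@H]1c1ccc(OCc5ccccc5)c(OCc5ccccc5)c1)c1cc(OCc5ccccc5)c(OCc5ccccc5)c(OCc5ccccc5)c1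
F5 | step 19 | 8-bromo analogue of 36 (bromine at C8 of M) | O=C(O[C@@H]1[C@@H](c2c(OCc5ccccc5)c(Br)c3c(c2OCc5ccccc5)[C@H](c2c(OCc5ccccc5)cc(OCc5ccccc5)c4c2O[C@H](c2ccc(OCc5ccccc5)c(OCc5ccccc5)c2)[C@@H](OCc5ccccc5)C4)[C@@H](OC(=O)c2cc(OCc5ccccc5)c(OCc5ccccc5)c(OCc5ccccc5)c2)[C@@H](c2ccc(OCc5ccccc5)c(OCc5ccccc5)c2)O3)c2c(OCc5ccccc5)cc(OCc5ccccc5)cc2O[C@@H]1c1ccc(OCc5ccccc5)c(OCc5ccccc5)c1)c1cc(OCc5ccccc5)c(OCc5ccccc5)c(OCc5ccccc5)c1
F6 | step 14 | 3,3-diethoxy-1-(triisopropylsiloxy)prop-1-yne | CCOC(OCC)C#CO[Si](C(C)C)(C(C)C)C(C)C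
F7 | step 14 | 5-benzyloxy-2-(diethoxymethyl)-6-(T residue)-3-(triisopropylsiloxy)phenol | O=C(O[C@@H]1[C@@H](c2c(OCc5ccccc5)cc(O[Si](C(C)C)(C(C)C)C(C)C)c(C(OCC)OCC)c2O)c2c(OCc5ccccc5)cc(OCc5ccccc5)cc2O[C@@H]1c1ccc(OCc5ccccc5)c(OCc5ccccc5)c1)c1cc(OCc5ccccc5)c(OCc5ccccc5)c(OCc5ccccc5)c1
F8 | step 14 | 1,5-bis(benzyloxy)-2-(diethoxymethyl)-6-(T residue)-3-(triisopropylsiloxy)benzene | O=C(O[C@@H]1[C@@H](c2c(OCc5ccccc5)cc(O[Si](C(C)C)(C(C)C)C(C)C)c(C(OCC)OCC)c2OCc5ccccc5)c2c(OCc5ccccc5)cc(OCc5ccccc5)cc2O[C@@H]1c1ccc(OCc5ccccc5)c(OCc5ccccc5)c1)c1cc(OCc5ccccc5)c(OCc5ccccc5)c(OCc5ccccc5)c1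
F9 | step 14 | 2,4-bis(benzyloxy)-3-(T residue)-6-(triisopropylsiloxy)benzaldehyde | O=C(O[C@@H]1[C@@H](c2c(OCc5ccccc5)cc(O[Si](C(C)C)(C(C)C)C(C)C)c(C=O)c2OCc5ccccc5)c2c(OCc5ccccc5)cc(OCc5ccccc5)cc2O[C@@H]1c1ccc(OCc5ccccc5)c(OCc5ccccc5)c1)c1cc(OCc5ccccc5)c(OCc5ccccc5)c(OCc5ccccc5)c1
F10 | step 7 | 1,1-bis(benzyloxy)ethene | C=C(OCc1ccccc1)OCc1ccccc1
F11 | step 7 | 3,3-bis(benzyloxy)-2-(T residue)cyclobutanone | O=C(O[C@@H]1[C@@H](C2C(=O)CC2(OCc5ccccc5)OCc5ccccc5)c2c(OCc5ccccc5)cc(OCc5ccccc5)cc2O[C@@H]1c1ccc(OCc5ccccc5)c(OCc5ccccc5)c1)c1cc(OCc5ccccc5)c(OCc5ccccc5)c(OCc5ccccc5)c1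
F12 | step 13 | ethyl 2-hydroxy-2-(L residue)acetate | CCOC(=O)C(O)c1c(OCc5ccccc5)cc(OCc5ccccc5)c2c1O[C@H](c1ccc(OCc5ccccc5)c(OCc5ccccc5)c1)[C@@H](OCc5ccccc5)C2
F13 | step 13 | ethyl 2-(tert-butyldimethylsiloxy)-2-(L residue)acetate | CCOC(=O)C(O[Si](C)(C)C(C)(C)C)c1c(OCc5ccccc5)cc(OCc5ccccc5)c2c1O[C@H](c1ccc(OCc5ccccc5)c(OCc5ccccc5)c1)[C@@H](OCc5ccccc5)C2
A1 | alternative 1 | 4-allyloxy-6-{[(2R,3R,4β)-5,7-bis(benzyloxy)-2-[3,4-bis(benzyloxy)phenyl]-3-(tert-butyldimethylsiloxy)chroman-4-yl]methyl}-2H-pyran-2-one | CC(C)(C)[Si](C)(C)O[C@@H]1[C@@H](CC2=CC(OCC=C)=CC(=O)O2)c2c(OCc5ccccc5)cc(OCc5ccccc5)cc2O[C@@H]1c1ccc(OCc5ccccc5)c(OCc5ccccc5)c1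
A2 | alternative 1 | 5-allyloxy-2-[(2R,3R,4β)-5,7-bis(benzyloxy)-2-[3,4-bis(benzyloxy)phenyl]-3-(tert-butyldimethylsiloxy)chroman-4-yl]benzene-1,3-diol | CC(C)(C)[Si](C)(C)O[C@@H]1[C@@H](c2c(O)cc(OCC=C)cc2O)c2c(OCc5ccccc5)cc(OCc5ccccc5)cc2O[C@@H]1c1ccc(OCc5ccccc5)c(OCc5ccccc5)c1
A3 | alternative 2 | bis-lactone: benzylated trimer skeleton with C2 of T and of M as lactone carbonyls and tert-butyldimethylsilyl ethers at both C3 | CC(C)(C)[Si](C)(C)O[C@@H]1[C@@H](c2c(OCc5ccccc5)cc3c(c2OCc5ccccc5)[C@H](c2c(OCc5ccccc5)cc(OCc5ccccc5)c4c2O[C@H](c2ccc(OCc5ccccc5)c(OCc5ccccc5)c2)[C@@H](OCc5ccccc5)C4)[C@@H](O[Si](C)(C)C(C)(C)C)C(=O)O3)c2c(OCc5ccccc5)cc(OCc5ccccc5)cc2OC1=O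
A4 | alternative 2 | 3,4-bis(benzyloxy)phenyllithium | [Li]c1ccc(OCc5ccccc5)c(OCc5ccccc5)c1
A5 | alternative 2 | bis(tert-butyldimethylsilyl ether) of the benzylated trimer (silyl ethers at C3 of T and of M) | CC(C)(C)[Si](C)(C)O[C@@H]1[C@@H](c2c(OCc5ccccc5)cc3c(c2OCc5ccccc5)[C@H](c2c(OCc5ccccc5)cc(OCc5ccccc5)c4c2O[C@H](c2ccc(OCc5ccccc5)c(OCc5ccccc5)c2)[C@@H](OCc5ccccc5)C4)[C@@H](O[Si](C)(C)C(C)(C)C)[C@@H](c2ccc(OCc5ccccc5)c(OCc5ccccc5)c2)O3)c2c(OCc5ccccc5)cc(OCc5ccccc5)cc2O[C@@H]1c1ccc(OCc5ccccc5)c(OCc5ccccc5)c1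
A6 | alternative 3 | 5-(tert-butyldimethylsiloxy)cyclohexane-1,3-dione | O=C1CC(O[Si](C)(C)C(C)(C)C)CC(=O)C1
A7 | alternative 3 | (E)-1-[3,4-bis(benzyloxy)phenyl]-3-(L residue)prop-2-en-1-one | O=C(/C=C/c1c(OCc5ccccc5)cc(OCc5ccccc5)c2c1O[C@H](c1ccc(OCc5ccccc5)c(OCc5ccccc5)c1)[C@@H](OCc5ccccc5)C2)c1ccc(OCc5ccccc5)c(OCc5ccccc5)c1
A8 | alternative 3 | 2-[3,4-bis(benzyloxy)phenyl]-7-(tert-butyldimethylsiloxy)-4-(L residue)-4,6,7,8-tetrahydro-5H-chromen-5-one (C7 unassigned) | O=C1CC(O[Si](C)(C)C(C)(C)C)CC2=C1[C@H](c1c(OCc5ccccc5)cc(OCc5ccccc5)c3c1O[C@H](c1ccc(OCc5ccccc5)c(OCc5ccccc5)c1)[C@@H](OCc5ccccc5)C3)C=C(c1ccc(OCc5ccccc5)c(OCc5ccccc5)c1)O2
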